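The earlier runs and the new flask are calculated from invented constants; noise was put on by code.

I decide to follow the gap, the share of the plateau still missing, and not the target made. I assume that a flask held at one temperature closes the same fraction of its gap in each equal stretch of time.

| flask | starting material | temperature | remark | time |
|---|---|---|---|---|
| Saturday's | 0.70 M | −5 °C | run made earlier |  |
| Monday's | 1.1 M | 30 °C | run made earlier |  |
| south | 0.50 M | 60 °C |  | 25 min |
| south-east | 0.50 M |  | at 0 °C until 20 min, from then on at 60 °C | 25 min |
| east | 0.50 M | 0 °C |  | 25 min |
| north-west | 0.50 M | 30 °C |  | 25 min |

| Saturday's: time / min | Saturday's: target / % | Monday's: time / min | Monday's: target / % |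
|---|---|---|---|
| 30.0 | 29.3 | 12.0 | 89.3 |
| 90.0 | 31.3 | 25.0 | 88.2 |
| 180 | 31.4 | 40.0 | 89.2 |
| 240 | 31.4 | 50.0 | 88.4 |
| 360 | 31.3 | 60.0 | 88.1 |

(standard deviation of a reading: 0.3 percentage points)

* which flask leads in amount of target, in percent of the starting material charged ("all alike" within 1.5 percentage points) (south / south-east / east / north-west / all alike)
* how much target is there at the end, in percent of the starting material charged: south
* how much target is there at the end, in percent of the starting material charged: south-east
* how much target is there at the end, in percent of the starting material charged: east
* how much target is there at the end, in percent of the starting material charged: north-west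

- a reading or a percentage of target counts all its forms, free or not

I let Saturday's last reading, 31.3%, stand for its plateau. At 30.0 min the gap reads 0.0639 of it, so the elapsed time over ln(1/gap) reads 10.9 min at −5 °C. This is my settling time (relaxation time). Monday's first reading, at 12.0 min, already reads higher than its last one, so I put its gap below the scatter of 0.3 percentage points, which on my assumption puts the settling time at 30 °C at about 2.11 min or less.

Two times now count in my reckoning of a flask: the settling time and the time it stands at its last temperature. I take warmer as quicker. East then has 25 min against 10.9 min, which on these assumptions leaves a gap of about 0.101 or less. South-east has 5.00 min at 60 °C against the 2.11 min or less reckoned for 30 °C, which on the same assumptions leaves about 0.0935 or less of its climb. By my reckoning, south-east ends close to south.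

The forecast agrees on that: “South-east's final 5 min at 60 °C should suffice, leaving it essentially tied with south.” It names south as the leader, with 98% in south, 97.5% in south-east, 41% in east and 88% in north-west.

The flasks give 87.3% in south, 91.3% in south-east, 36.9% in east and 77.4% in north-west, so south-east leads. At the end, south holds 5.39% as homo dimer and south-east 1.45%. East stands at 33.4% at 12.5 min, against 36.9% at 250 min. With the later value as its plateau, east's settling time at 0 °C reckons to 5.29 min, shorter than the 10.9 min read at −5 °C in Saturday's run.

    starting material ⇌ target (K = 14.1, k = 0.00247 /s, Ea = 75.0 kJ/mol, ΔH = 13.0 kJ/mol)
    target ⇌ isomer of the product (K = 1.60, k = 0.00170 /s, Ea = 81.0 kJ/mol, ΔH = −32.0 kJ/mol)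
    isomer of the product ⇌ starting material (k = 0.00798 /s, Ea = 81.0 kJ/mol)
    crystals ⇌ target, rate k4*(cs4 - [target]) while solid is left; crystals form when [target] > cs4 (solubility = 0.240 M, k = 0.190 /s)
    2 starting material → homo dimer (k = 0.00108 /M/s, Ea = 67.0 kJ/mol)
    (constants at 0 °C)

South-east read at 6.0 min is still at 0 °C, as east is, so with east's settling time the gap is 0.321 and the target 25.1%. The computed flask gives 24.9%.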